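The plan cuts the pyrrole ring at N1–C2 and removes the C3 bromine in the same retrosynthetic stroke. It exploits the fact that C2 and C3 of the pyrrole ring both carry bromine: a bromoethynyl group ortho to a sulfonamide nitrogen already contains C3, C2 and the C2–Br bond. A single electrophilic bromination then closes the five-membered ring through nitrogen and places bromine on C3, so no preformed indole has to be brominated regioselectively. The C5 and C6 bromines of the benzene ring are carried from 3,4-dibromoaniline. The cyclisation substrate is N-tosyl-4,5-dibromo-2-(bromoethynyl)aniline; detosylation ends the route.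

Key step: step 5

Assumption: the target has no stereocentre or other stereogenic element, so the route needs no stereocontrol.

Step 1
Reactants: 1 3,4-dibromoaniline
Product: 2 4,5-dibromo-2-iodoaniline
Conditions: NIS (1.0 equiv), AcOH, rt, dark
Reagents that add atoms: N-iodosuccinimide, O=C1CCC(=O)N1I
Why: Electrophilic aromatic iodination (SEAr) of an aniline: the amino group directs ortho/para, the para position is blocked by bromine and the ortho position between NH2 and Br is crowded, so iodine should enter at the open ortho carbon C6, which is C2 of the product.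

Step 2
Reactants: 2 4,5-dibromo-2-iodoaniline; 3 trimethylsilylacetylene
Product: 4 4,5-dibromo-2-[(trimethylsilyl)ethynyl]aniline
Conditions: PdCl2(PPh3)2 (2 mol%), CuI (4 mol%), Et3N, THF, rt
Reagents that add atoms: none
Why: Sonogashira coupling: oxidative addition of Pd(0) into the C–I bond is far faster than into C–Br at room temperature, so the alkyne should be installed only ortho to nitrogen while both aryl bromides and the free amine survive.

Step 3
Reactants: 4 4,5-dibromo-2-[(trimethylsilyl)ethynyl]aniline; 5 4-toluenesulfonyl chloride
Product: 6 N-{4,5-dibromo-2-[(trimethylsilyl)ethynyl]phenyl}-4-methylbenzenesulfonamide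
Conditions: TsCl (1.2 equiv), pyridine, CH2Cl2, 0 °C to rt
Reagents that add atoms: none
Why: N-Sulfonylation of an aniline with a sulfonyl chloride under pyridine catalysis: the weakly nucleophilic, ortho-substituted amine should stop at the monosulfonamide, and the C-silyl alkyne and aryl bromides are inert to these conditions.

Step 4
Reactants: 6 N-{4,5-dibromo-2-[(trimethylsilyl)ethynyl]phenyl}-4-methylbenzenesulfonamide
Product: 7 N-[4,5-dibromo-2-(bromoethynyl)phenyl]-4-methylbenzenesulfonamide
Conditions: NBS (1.1 equiv), AgNO3 (10 mol%), acetone, rt, dark
Reagents that add atoms: N-bromosuccinimide, O=C1CCC(=O)N1Br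
Why: Silver-catalysed bromodesilylation of an alkynylsilane: Ag(I) converts the C(sp)–Si bond into a silver acetylide that takes Br+ from NBS at carbon, a process that should outpace attack on the electron-poor triple bond or on the neutral sulfonamide in base-free acetone.

Step 5
Reactants: 7 N-[4,5-dibromo-2-(bromoethynyl)phenyl]-4-methylbenzenesulfonamide
Product: 8 2,3,5,6-tetrabromo-1-(4-methylbenzenesulfonyl)-1H-indole
Conditions: NBS (1.05 equiv), dry MeCN, rt to 50 °C, dark
Reagents that add atoms: N-bromosuccinimide, O=C1CCC(=O)N1Br
Why: NBS transfers Br+ to the bromoalkyne to give a bridged bromirenium ion (possibly relayed through an N-bromosulfonamide), the sulfonamide nitrogen opens it anti at the bromine-bearing terminal carbon, and loss of the N–H proton to the succinimide anion leaves the aromatic N-tosyl-2,3-dibromoindole. The closest known reaction type is the electrophilic halocyclisation of N-sulfonyl-2-alkynylanilines to 3-haloindoles. The pyrrole ring closes in 5-endo-dig mode, the only accessible one because attack at the aryl-bound alkyne carbon would need a strained 4-exo closure. No stereocentre is formed. The step needs chemoselectivity for nitrogen capture over double bromine addition to the alkyne, hydration of the activated alkyne and substitution at the arene carbon ortho to nitrogen; the ortho-held intramolecular nucleophile, the absence of free bromide and water, one equivalent of reagent and a benzene ring deactivated by two bromines and the N-sulfonyl group should secure it. The lone pairs of the alkyne bromine also stabilise developing positive charge at the carbon under attack, which should offset the lower nucleophilicity of a haloalkyne.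

Step 6
Reactants: 8 2,3,5,6-tetrabromo-1-(4-methylbenzenesulfonyl)-1H-indole
Product: 9 2,3,5,6-tetrabromo-1H-indole
Conditions: Cs2CO3 (3 equiv), THF/MeOH (2:1), rt
Reagents that add atoms: none
Why: Base-mediated N-desulfonylation (methanolysis at sulfur): the tetrabromoindolide is a good leaving group, so carbonate/methanol at room temperature should cleave the N–S bond without touching the four C–Br bonds, which a reductive detosylation would endanger.

Compound list
1 | 3,4-dibromoaniline | Nc1ccc(Br)c(Br)c1 | starting material
2 | 4,5-dibromo-2-iodoaniline | Nc1cc(Br)c(Br)cc1I | intermediate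
3 | trimethylsilylacetylene | C[Si](C)(C)C#C | starting material
4 | 4,5-dibromo-2-[(trimethylsilyl)ethynyl]aniline | Nc1cc(Br)c(Br)cc1C#C[Si](C)(C)C | intermediate
5 | 4-toluenesulfonyl chloride | Cc1ccc(cc1)S(=O)(=O)Cl | starting material
6 | N-{4,5-dibromo-2-[(trimethylsilyl)ethynyl]phenyl}-4-methylbenzenesulfonamide | Cc1ccc(cc1)S(=O)(=O)Nc1cc(Br)c(Br)cc1C#C[Si](C)(C)C | intermediate
7 | N-[4,5-dibromo-2-(bromoethynyl)phenyl]-4-methylbenzenesulfonamide | Cc1ccc(cc1)S(=O)(=O)Nc1cc(Br)c(Br)cc1C#CBr | intermediate
8 | 2,3,5,6-tetrabromo-1-(4-methylbenzenesulfonyl)-1H-indole | Cc1ccc(cc1)S(=O)(=O)n1c(Br)c(Br)c2cc(Br)c(Br)cc21 | intermediate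
9 | 2,3,5,6-tetrabromo-1H-indole | Brc1cc2[nH]c(Br)c(Br)c2cc1Br | target

Total step count: 6
Longest linear sequence: 6 steps (1 to 9)

Steps most likely to fail

Step 5. The electron-poor bromoalkyne may be activated too slowly by NBS, or the activated alkyne may be diverted by hydration or by over-bromination instead of ring closure. The fallback sets out from 4 and returns at 8, building the indole first and adding the pyrrole bromines one at a time. Alkoxide-mediated 5-endo-dig hydroamination with loss of the silyl group (KOtBu, NMP, rt) should give 5,6-dibromo-1H-indole F1. N-Sulfonylation (NaH, TsCl, THF, 0 °C) should give 5,6-dibromo-1-tosylindole F2. Electrophilic substitution at C3 (Br2, CH2Cl2, rt) should give 3,5,6-tribromo-1-tosylindole F3. Deprotonation at C2 with LDA (THF, −78 °C; an amide base avoids bromine–lithium exchange) and quenching with 1,2-dibromotetrachloroethane should deliver 8.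

Step 4. Silver(I) or NBS may trigger premature ring closure or N-bromination of the free sulfonamide while the C–Si bond is being exchanged. The fallback sets out from 6 and returns at 7 and avoids silver altogether. Protodesilylation (K2CO3, MeOH, rt) should give N-(4,5-dibromo-2-ethynylphenyl)-4-methylbenzenesulfonamide F4. Double deprotonation (LDA, 2.1 equiv, THF, −78 °C) then forms the N,C-dianion, whose acetylide carbon is by far the stronger nucleophile. It should be brominated by one equivalent of 1,2-dibromotetrachloroethane, and a cold quench should give 7.

Step 6. Methoxide may attack C2 with displacement of bromide, or the liberated indolide may be N-methylated by the sulfonate ester formed during methanolysis. The fallback sets out from 4 and returns at 9, replacing tosyl by a sulfonyl group that is removed by thiolate ipso-substitution instead of alkoxide attack at sulfur. NsCl/pyridine should give N-{4,5-dibromo-2-[(trimethylsilyl)ethynyl]phenyl}-2-nitrobenzenesulfonamide F5. Bromodesilylation (NBS, cat. AgNO3, acetone) should give N-[4,5-dibromo-2-(bromoethynyl)phenyl]-2-nitrobenzenesulfonamide F6. Bromocyclisation with NBS in MeCN should give 2,3,5,6-tetrabromo-1-(2-nitrobenzenesulfonyl)-1H-indole F7. Thiolate cleavage (PhSH, K2CO3, DMF, rt) should then release 9.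

Further compounds
F1 | step 5 | 5,6-dibromo-1H-indole | Brc1cc2cc[nH]c2cc1Br
F2 | step 5 | 5,6-dibromo-1-tosylindole | Cc1ccc(cc1)S(=O)(=O)n1ccc2cc(Br)c(Br)cc21
F3 | step 5 | 3,5,6-tribromo-1-tosylindole | Cc1ccc(cc1)S(=O)(=O)n1cc(Br)c2cc(Br)c(Br)cc21
F4 | step 4 | N-(4,5-dibromo-2-ethynylphenyl)-4-methylbenzenesulfonamide | Cc1ccc(cc1)S(=O)(=O)Nc1cc(Br)c(Br)cc1C#C
F5 | step 6 | N-{4,5-dibromo-2-[(trimethylsilyl)ethynyl]phenyl}-2-nitrobenzenesulfonamide | O=[N+]([O-])c1ccccc1S(=O)(=O)Nc1cc(Br)c(Br)cc1C#C[Si](C)(C)C
F6 | step 6 | N-[4,5-dibromo-2-(bromoethynyl)phenyl]-2-nitrobenzenesulfonamide | O=[N+]([O-])c1ccccc1S(=O)(=O)Nc1cc(Br)c(Br)cc1C#CBr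
F7 | step 6 | 2,3,5,6-tetrabromo-1-(2-nitrobenzenesulfonyl)-1H-indole | O=[N+]([O-])c1ccccc1S(=O)(=O)n1c(Br)c(Br)c2cc(Br)c(Br)cc21
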